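Readings and results were computed on assumed constants.

In the cedar run G came more slowly late than early: it gained 13.1% in the first 10.0 s and 12 percentage points in the last 30.0 s, although X still stood at 73.9% when that last stretch began. A rate first order in X would follow X, and this one falls faster, so a second concentration is at work. Enzyme D may be turning into L, or G may be holding D back, which is product inhibition.

the same everywhere: D 0.01 mol%

| charge | X | temperature | remark | time |
|---|---|---|---|---|
| maple | 0.21 M | −8 °C | run made earlier |  |
| cedar | 0.33 M | 17 °C | run made earlier |  |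
| south | 0.15 M |  | at −3 °C until 50 s, from then on at 37 °C | 2.5 min |
| north-west | 0.15 M | −3 °C |  | 2.5 min |
| west | 0.15 M | 17 °C |  | 2.5 min |
| north | 0.15 M | 37 °C |  | 2.5 min |

maple run (percent of the X charged)

| time / min | G / % | X / % |
|---|---|---|
| 0.417 | 10.3 | 89.8 |
| 0.833 | 17.2 | 82.6 |
| 1.33 | 24.0 | 75.6 |
| 1.50 | 25.8 | 75.2 |
| 2.00 | 30.0 | 69.4 |
| 2.50 | 32.4 | 66.2 |

cedar run (percent of the X charged)

| time / s | G / % | X / % |
|---|---|---|
| 10.0 | 13.1 | 86.5 |
| 12.0 | 14.9 | 85.1 |
| 20.0 | 20.7 | 80.0 |
| 30.0 | 26.7 | 73.9 |
| 60.0 | 38.9 | 61.7 |

(readings scatter by 0.5 percentage points)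

- which flask leads in amount of G, in percent of the X charged ("all alike" within 1.5 percentage points) (south / north-west / west / north / all alike)
- how much G is there at the end, in percent of the X charged: south
- how much G is there at the end, in percent of the X charged: north-west
- how much G is there at the end, in percent of the X charged: west
- how much G is there at the end, in percent of the X charged: north

The reckoning here tries the second of these, with the rate proportional to X over G. With g the share of X turned to G and x the share left, dg/dt = c·x/g, which integrates to a G clock, Y = ln(X charged / X left) − g = c·t. At a fixed loading the charge of X cancels from c, since D and G both scale with it. Maple gives Y/t of 0.0269 min⁻¹ at 1.50 min and 0.0270 min⁻¹ at 2.50 min. Cedar gives 0.0872 min⁻¹ at 30.0 s, still climbing, and 0.104 min⁻¹ at 60.0 s, which is read as the clock rate at 17 °C. The last readings serve, as G stands lower early on.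

These two rates give an Arrhenius energy of 34.4 kJ mol⁻¹, hence 0.0361 min⁻¹ at −3 °C and 0.260 min⁻¹ at 37 °C. Y depends on g alone, so in south it simply adds across the change, reaching 0.463. North reaches 0.650, west 0.259 and north-west 0.0902. Solved for g, this reckoning gives 68.0% in south, 75.3% in north, 55.6% in west and 37.0% in north-west, with north ahead.

The forecast also names north but stands lower in north and south: 60% for south, 35% for north-west, 57% for west and 66% for north. Its grounds weigh dying D against a surviving tail: “I hedge between these, so north leads, south is close behind”.

The flasks give 68.0% in south, 37.5% in north-west, 56.9% in west and 75.4% in north, which leads.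

    D → L (k = 0.00220 min⁻¹, Ea = 281 kJ mol⁻¹)
    X + D → G + D, rate k2*[X]*[D]/(1 + ([X]/Km2) + ([G]/Kp2)) (0.0620 M, 5.50 mM, k = 5.60 × 10⁵ M⁻¹ min⁻¹, Ea = 29.0 kJ mol⁻¹)
    (constants at 37 °C)

North ends with G at 113 mM against the inhibition constant of G of 5.5 mM, and its result reads Y = 0.648 against the 0.650 reckoned. A neighbour flask, like north but kept at 22 °C, has a clock rate of 0.132 min⁻¹ from the same two runs, so Y = 0.330 at 2.50 min and g = 60.6%. That neighbour ends with G at 61.8% of the X charged.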